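**Retrosynthetic overview**

1. The diene is cut at its central sp2–sp2 single bond (Negishi coupling) into head-group (E)-vinyl iodide 15 and terpenoid alkyne 26. Carboalumination of 26 supplies the vinylic methyl and the E geometry. 26 comes from (S)-citronellyl bromide (remote methyl centre), 1-(trimethylsilyl)propyne and 3-bromofuran.
2. The furanone ring is cut at O1–C5 and C3–C4: a propanoate C,O-dinucleophile plus a 1,2-dielectrophile, realised as a one-pot SN2 acyloxylation / Dieckmann ring-switch on the α-triflyloxy δ-lactone 9.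
3. Enabling feature: furanone C4 (enol carbon) and C5 (O-bearing stereocentre), with side-chain carbons C1', C2' and the carbon that becomes C3', close through one oxygen into a six-membered lactone (C4 = lactone C=O, C5 = α-carbon carrying OTf, ring O on the future C3'). That ring oxygen is the leaving group of the Claisen step and returns as the CH2OH handle; the acidic O=C2–C3=C4–OH unit is the thermodynamic sink.
4. Ring order: γ-lactone 1 (glutamic acid pool; relays its centre to the side-chain methyl centre by trans-methylation) → δ-lactone 8 (oxidation/reduction ring switch) → furan-2(5H)-one 12 (key step). The furan ring is bought as 3-bromofuran.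
5. Both temporary lactones are consumed by step 7; the enol methyl ether is put on in step 8 and removed in step 17.

Key step: step 7

Remark: the tetronic acid is written as its 4-hydroxyfuran-2(5H)-one tautomer throughout; compounds 1, 10, 16, 17 and 23 are taken to be commercial.

**Route**

Step 1
Reactants: 1 (5S)-5-(hydroxymethyl)dihydrofuran-2(3H)-one
Product: 2 (5S)-5-[(trityloxy)methyl]dihydrofuran-2(3H)-one
Conditions: TrCl, pyridine, DMAP (cat.), CH2Cl2, rt
Reagents that add atoms: trityl chloride, ClC(c1ccccc1)(c1ccccc1)c1ccccc1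
Why: Tritylation of the primary alcohol (SN1-type etherification) installs a bulky group that should shield one face of the lactone in the next step.

Step 2
Reactants: 2 (5S)-5-[(trityloxy)methyl]dihydrofuran-2(3H)-one
Product: 4 (3R,5S)-3-methyl-5-[(trityloxy)methyl]dihydrofuran-2(3H)-one, via lithium enolate 3 (not isolated)
Conditions: LDA, THF, –78 °C; then MeI, –78 °C
Reagents that add atoms: iodomethane, CI
Why: Lactone enolate alkylation should occur anti to the CH2OTr group (1,3-induction across the five-membered ring), setting the methyl-bearing centre as 3R (trans); any cis isomer would be removed by chromatography.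

Step 3
Reactants: 4 (3R,5S)-3-methyl-5-[(trityloxy)methyl]dihydrofuran-2(3H)-one
Product: 5 (3R,5S)-5-(hydroxymethyl)-3-methyldihydrofuran-2(3H)-one
Conditions: AcOH/H2O (4:1), 50 °C
Reagents that add atoms: none
Why: Acid-catalysed solvolysis of the trityl ether through the trityl cation should leave the lactone and both stereocentres untouched.

Step 4
Reactants: 5 (3R,5S)-5-(hydroxymethyl)-3-methyldihydrofuran-2(3H)-one
Product: 6 (2S,4R)-4-methyl-5-oxotetrahydrofuran-2-carboxylic acid
Conditions: TEMPO (cat.), PhI(OAc)2, MeCN/H2O (1:1), rt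
Reagents that add atoms: water, O
Why: Nitroxyl-catalysed oxidation of a primary alcohol to the acid through the aldehyde hydrate runs near neutral pH and should not epimerise either α-centre.

Step 5
Reactants: 6 (2S,4R)-4-methyl-5-oxotetrahydrofuran-2-carboxylic acid
Product: 8 (3S,5R)-3-hydroxy-5-methyltetrahydro-2H-pyran-2-one, via dihydroxy acid 7 (not isolated)
Conditions: LiBH4 (2.5 equiv), THF/MeOH, 0 °C → rt; then 2 M HCl; then TsOH (cat.), PhMe, 80 °C
Reagents that add atoms: none
Why: LiBH4 reduces lactones but not lithium carboxylates, so only the γ-lactone carbonyl should be reduced; on acidification the 5-hydroxy acid should close to the six-membered lactone, the only ring open to it, with no stereocentre touched (cis-3,5 product).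

Step 6
Reactants: 8 (3S,5R)-3-hydroxy-5-methyltetrahydro-2H-pyran-2-one
Product: 9 (3S,5R)-5-methyl-2-oxotetrahydro-2H-pyran-3-yl trifluoromethanesulfonate
Conditions: Tf2O, pyridine, CH2Cl2, –40 → –10 °C; used without purification
Reagents that add atoms: trifluoromethanesulfonic anhydride, O=S(=O)(OS(=O)(=O)C(F)(F)F)C(F)(F)F
Why: O-sulfonylation of an α-hydroxy lactone breaks no bond to carbon, so the configuration should be retained, as with α-triflyloxy esters.

Step 7
Reactants: 9 (3S,5R)-5-methyl-2-oxotetrahydro-2H-pyran-3-yl trifluoromethanesulfonate; 10 sodium propanoate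
Product: 12 (5R)-4-hydroxy-5-[(2R)-3-hydroxy-2-methylpropyl]-3-methylfuran-2(5H)-one, via trans-propanoate ester 11 (not isolated)
Conditions: 10 (1.1 equiv), 15-crown-5, THF, –20 → 0 °C; then LiHMDS (2.5 equiv), –78 → 0 °C; then 1 M HCl
Reagents that add atoms: none
Why: Propanoate displaces the triflate at the lactone α-carbon by SN2 (O1–C5 bond, inversion) to give trans ester 11; LiHMDS then forms the ester enolate at the propanoyl CH2, which adds to the lactone carbonyl (C3–C4 bond), the tetrahedral alkoxide expels the ring oxygen as the side-chain alkoxide, and deprotonation of the 2,4-dione to the tetronate makes the sequence irreversible. The closest known reaction types are the carboxylate displacement of α-triflyloxy esters and lactones with inversion and the Dieckmann (intramolecular Claisen) cyclisation of α-acyloxy esters to tetronic acids. The furanone ring closes by 5-exo-trig attack of the enolate on the lactone C=O through a cis-fused bicyclic tetrahedral intermediate, and the six-membered lactone opens in the same event. C5 of the furanone is set as R by the stereospecific inversion of the (3S)-triflate, and the methyl-bearing centre is carried through untouched. The step needs substitution over E2 elimination and O- over C-alkylation, which is secured by letting the weakly basic carboxylate react with the triflate before any strong base is present, and it needs enolisation at the propanoyl CH2 instead of the ring α-CH, which is favoured by the low temperature, by fast intramolecular trapping of the ester enolate and by the tetronate being the thermodynamic sink.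

Step 8
Reactants: 12 (5R)-4-hydroxy-5-[(2R)-3-hydroxy-2-methylpropyl]-3-methylfuran-2(5H)-one
Product: 13 (5R)-5-[(2R)-3-hydroxy-2-methylpropyl]-4-methoxy-3-methylfuran-2(5H)-one
Conditions: TMSCHN2, PhMe/MeOH (4:1), 0 °C
Reagents that add atoms: (trimethylsilyl)diazomethane, C[Si](C)(C)C=[N+]=[N-]
Why: A diazoalkane methylates only the acidic enol (protonation, then SN2 on the methyldiazonium ion), so the neutral primary alcohol should stay free.

Step 9
Reactants: 13 (5R)-5-[(2R)-3-hydroxy-2-methylpropyl]-4-methoxy-3-methylfuran-2(5H)-one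
Product: 14 (2R)-3-[(2R)-3-methoxy-4-methyl-5-oxo-2,5-dihydrofuran-2-yl]-2-methylpropanal
Conditions: Dess–Martin periodinane, CH2Cl2, 0 °C → rt; used at once
Reagents that add atoms: none
Why: Dess–Martin oxidation is non-basic, so the α-methyl aldehyde should form without epimerisation.

Step 10
Reactants: 14 (2R)-3-[(2R)-3-methoxy-4-methyl-5-oxo-2,5-dihydrofuran-2-yl]-2-methylpropanal
Product: 15 (5R)-5-[(2R,3E)-4-iodo-2-methylbut-3-en-1-yl]-4-methoxy-3-methylfuran-2(5H)-one
Conditions: CrCl2, CHI3, THF/dioxane (1:6), rt
Reagents that add atoms: iodoform, IC(I)I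
Why: Takai iodo-olefination (addition of a gem-dichromium species, then anti elimination) should give the E-vinyl iodide under non-basic conditions that spare the α-stereocentre.

Step 11
Reactants: 16 1-(trimethylsilyl)propyne; 17 (S)-citronellyl bromide [(6S)-8-bromo-2,6-dimethyloct-2-ene]
Product: 19 trimethyl[(6R)-6,10-dimethylundec-9-en-1-yn-1-yl]silane, via lithiated silylpropyne 18 (not isolated)
Conditions: n-BuLi, THF, –78 °C; then 17, DMPU, –78 °C → rt
Reagents that add atoms: none
Why: Propargylic lithiation of the silylpropyne and SN2 alkylation with a primary bromide add the three-carbon alkyne unit; the stereocentre is remote and unaffected (the descriptor changes only by priority).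

Step 12
Reactants: 19 trimethyl[(6R)-6,10-dimethylundec-9-en-1-yn-1-yl]silane
Product: 21 (4R)-4-methyl-9-(trimethylsilyl)non-8-yn-1-ol, via aldehyde 20 (not isolated)
Conditions: O3, CH2Cl2/MeOH, –78 °C (Sudan III end point); then NaBH4, –78 °C → rt
Reagents that add atoms: ozone, [O-][O+]=O
Why: Ozone should attack the electron-rich trisubstituted alkene far faster than the silyl alkyne, and borohydride work-up reduces the ozonolysis products directly to the alcohol.

Step 13
Reactants: 21 (4R)-4-methyl-9-(trimethylsilyl)non-8-yn-1-ol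
Product: 22 [(6R)-9-iodo-6-methylnon-1-yn-1-yl]trimethylsilane
Conditions: I2, PPh3, imidazole, CH2Cl2, 0 °C → rt
Reagents that add atoms: iodine, II
Why: Appel-type iodination (SN2 on the alkoxyphosphonium ion) of a primary alcohol is reliable and leaves the silyl alkyne alone.

Step 14
Reactants: 22 [(6R)-9-iodo-6-methylnon-1-yn-1-yl]trimethylsilane; 23 3-bromofuran
Product: 25 [(6S)-9-(furan-3-yl)-6-methylnon-1-yn-1-yl]trimethylsilane, via alkylzinc iodide 24 (not isolated)
Conditions: Zn dust (TMSCl-activated), LiCl, THF, 40 °C; then 23, Pd(OAc)2 (2 mol%), SPhos (4 mol%), rt → 50 °C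
Reagents that add atoms: none
Why: Zinc insertion into the primary iodide followed by Negishi sp3–sp2 coupling with a heteroaryl bromide should attach the chain at furan C3 only; the bulky biaryl phosphine suppresses β-hydride elimination.

Step 15
Reactants: 25 [(6S)-9-(furan-3-yl)-6-methylnon-1-yn-1-yl]trimethylsilane
Product: 26 3-[(4R)-4-methylnon-8-yn-1-yl]furan
Conditions: K2CO3 (cat.), MeOH, rt
Reagents that add atoms: none
Why: Base-catalysed methanolysis of the alkynyl C–Si bond is mild enough for the furan.

Step 16
Reactants: 26 3-[(4R)-4-methylnon-8-yn-1-yl]furan; 15 (5R)-5-[(2R,3E)-4-iodo-2-methylbut-3-en-1-yl]-4-methoxy-3-methylfuran-2(5H)-one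
Product: 29 (5R)-5-[(2R,3E,5E,10R)-13-(furan-3-yl)-2,6,10-trimethyltrideca-3,5-dien-1-yl]-4-methoxy-3-methylfuran-2(5H)-one, via alkenylalane 27 (not isolated), via alkenylzinc chloride 28 (not isolated)
Conditions: Me3Al (2 equiv), Cp2ZrCl2 (20 mol%), CH2Cl2, 0 °C → rt; volatiles removed; then ZnCl2 (1 equiv), THF; then 15, Pd(PPh3)4 (5 mol%), rt
Reagents that add atoms: trimethylaluminium, C[Al](C)C
Why: Zirconium-catalysed syn-carboalumination puts the methyl on the internal and the metal on the terminal alkyne carbon (E trisubstituted alkene), and Negishi alkenyl–alkenyl coupling proceeds with retention at both partners, so the (3E,5E)-diene should result.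

Step 17
Reactants: 29 (5R)-5-[(2R,3E,5E,10R)-13-(furan-3-yl)-2,6,10-trimethyltrideca-3,5-dien-1-yl]-4-methoxy-3-methylfuran-2(5H)-one
Product: 30 (5R)-5-[(2R,3E,5E,10R)-13-(furan-3-yl)-2,6,10-trimethyltrideca-3,5-dien-1-yl]-4-hydroxy-3-methylfuran-2(5H)-one (CNP0246504.1)
Conditions: LiCl, DMSO, 60 °C; then pH 3 phosphate buffer
Reagents that add atoms: none
Why: Chloride demethylates the vinylogous methyl ester by SN2 at the methyl group (tetronate as leaving group) under neutral conditions that the diene, the furan and the C5 centre should tolerate.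

**Compound list**

1 | (5S)-5-(hydroxymethyl)dihydrofuran-2(3H)-one | O=C1O[C@H](CO)CC1 | starting material
2 | (5S)-5-[(trityloxy)methyl]dihydrofuran-2(3H)-one | O=C1O[C@H](COC(c2ccccc2)(c2ccccc2)c2ccccc2)CC1 | intermediate
3 | lithium (5S)-5-[(trityloxy)methyl]-4,5-dihydrofuran-2-olate (lithium enolate of 2) | [Li]OC1=CC[C@@H](COC(c2ccccc2)(c2ccccc2)c2ccccc2)O1 | intermediate
4 | (3R,5S)-3-methyl-5-[(trityloxy)methyl]dihydrofuran-2(3H)-one | O=C1O[C@H](COC(c2ccccc2)(c2ccccc2)c2ccccc2)C[C@H]1C | intermediate
5 | (3R,5S)-5-(hydroxymethyl)-3-methyldihydrofuran-2(3H)-one | O=C1O[C@H](CO)C[C@H]1C | intermediate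
6 | (2S,4R)-4-methyl-5-oxotetrahydrofuran-2-carboxylic acid | O=C1O[C@H](C(=O)O)C[C@H]1C | intermediate
7 | (2S,4R)-2,5-dihydroxy-4-methylpentanoic acid | OC(=O)[C@@H](O)C[C@@H](C)CO | intermediate
8 | (3S,5R)-3-hydroxy-5-methyltetrahydro-2H-pyran-2-one | O=C1[C@@H](O)C[C@@H](C)CO1 | intermediate
9 | (3S,5R)-5-methyl-2-oxotetrahydro-2H-pyran-3-yl trifluoromethanesulfonate | O=C1[C@@H](OS(=O)(=O)C(F)(F)F)C[C@@H](C)CO1 | intermediate
10 | sodium propanoate | CCC(=O)[O-].[Na+] | starting material
11 | (3R,5R)-5-methyl-2-oxotetrahydro-2H-pyran-3-yl propanoate | O=C1[C@H](OC(=O)CC)C[C@@H](C)CO1 | intermediate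
12 | (5R)-4-hydroxy-5-[(2R)-3-hydroxy-2-methylpropyl]-3-methylfuran-2(5H)-one | CC1=C(O)[C@@H](C[C@@H](C)CO)OC1=O | intermediate
13 | (5R)-5-[(2R)-3-hydroxy-2-methylpropyl]-4-methoxy-3-methylfuran-2(5H)-one | CC1=C(OC)[C@@H](C[C@@H](C)CO)OC1=O | intermediate
14 | (2R)-3-[(2R)-3-methoxy-4-methyl-5-oxo-2,5-dihydrofuran-2-yl]-2-methylpropanal | CC1=C(OC)[C@@H](C[C@@H](C)C=O)OC1=O | intermediate
15 | (5R)-5-[(2R,3E)-4-iodo-2-methylbut-3-en-1-yl]-4-methoxy-3-methylfuran-2(5H)-one | CC1=C(OC)[C@@H](C[C@@H](C)/C=C/I)OC1=O | intermediate
16 | 1-(trimethylsilyl)propyne | CC#C[Si](C)(C)C | starting material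
17 | (S)-citronellyl bromide, (6S)-8-bromo-2,6-dimethyloct-2-ene | C[C@@H](CCC=C(C)C)CCBr | starting material
18 | [3-(trimethylsilyl)prop-2-yn-1-yl]lithium | [Li]CC#C[Si](C)(C)C | intermediate
19 | trimethyl[(6R)-6,10-dimethylundec-9-en-1-yn-1-yl]silane | C[C@@H](CCC=C(C)C)CCCC#C[Si](C)(C)C | intermediate
20 | (4R)-4-methyl-9-(trimethylsilyl)non-8-ynal | C[C@@H](CCC=O)CCCC#C[Si](C)(C)C | intermediate
21 | (4R)-4-methyl-9-(trimethylsilyl)non-8-yn-1-ol | C[C@@H](CCCO)CCCC#C[Si](C)(C)C | intermediate
22 | [(6R)-9-iodo-6-methylnon-1-yn-1-yl]trimethylsilane | C[C@@H](CCCI)CCCC#C[Si](C)(C)C | intermediate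
23 | 3-bromofuran | Brc1ccoc1 | starting material
24 | iodo[(4R)-4-methyl-9-(trimethylsilyl)non-8-yn-1-yl]zinc | C[C@@H](CCC[Zn]I)CCCC#C[Si](C)(C)C | intermediate
25 | [(6S)-9-(furan-3-yl)-6-methylnon-1-yn-1-yl]trimethylsilane | C[C@@H](CCCc1ccoc1)CCCC#C[Si](C)(C)C | intermediate
26 | 3-[(4R)-4-methylnon-8-yn-1-yl]furan | C[C@@H](CCCc1ccoc1)CCCC#C | intermediate
27 | [(1E,6S)-9-(furan-3-yl)-2,6-dimethylnon-1-en-1-yl]dimethylalumane | C[Al](C)/C=C(\C)CCC[C@@H](C)CCCc1ccoc1 | intermediate
28 | chloro[(1E,6S)-9-(furan-3-yl)-2,6-dimethylnon-1-en-1-yl]zinc | Cl[Zn]/C=C(\C)CCC[C@@H](C)CCCc1ccoc1 | intermediate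
29 | (5R)-5-[(2R,3E,5E,10R)-13-(furan-3-yl)-2,6,10-trimethyltrideca-3,5-dien-1-yl]-4-methoxy-3-methylfuran-2(5H)-one | CC1=C(OC)[C@@H](C[C@@H](C)/C=C/C=C(\C)CCC[C@@H](C)CCCc2ccoc2)OC1=O | intermediate
30 | (5R)-5-[(2R,3E,5E,10R)-13-(furan-3-yl)-2,6,10-trimethyltrideca-3,5-dien-1-yl]-4-hydroxy-3-methylfuran-2(5H)-one | CC1=C(O)[C@@H](C[C@@H](C)/C=C/C=C(\C)CCC[C@@H](C)CCCc2ccoc2)OC1=O | target

**Step count and risks**

Total steps: 17. Longest linear sequence: 12 (steps 1–10, 16, 17); steps 11–15 form the second branch.

Steps most likely to fail: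

1. Step 7. The triflate may be lost by E2 elimination in the first stage. In the second stage, enolisation at the ring α-carbon instead of the propanoyl CH2 would erode the configuration of the future C5, and the Claisen step could stall or reverse. The fallback replaces base-mediated enolate formation by reductive enolate formation. It sets out from 9: displacement with sodium 2-bromopropanoate (15-crown-5, THF, –20 °C) should give (3R,5R)-5-methyl-2-oxotetrahydro-2H-pyran-3-yl 2-bromopropanoate F1 (mixture at the bromine-bearing carbon, which is of no consequence). SmI2 (2.2 equiv, THF, –78 °C) should then generate the samarium enolate only at the C–Br carbon and close the furanone by a Reformatsky-type intramolecular acylation of the lactone carbonyl under non-basic conditions. Acidic work-up returns to the route at 12.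

2. Step 16. Methyl transfer from residual methylaluminium species to the vinyl iodide, addition of aluminium reagents to the butenolide carbonyl, homocoupling, and carry-over of the regioisomeric carbometalation product may all lower the efficiency of the one-pot coupling. The fallback separates metalation from coupling and changes the nucleophile to boron. It sets out from 26: carboalumination as in step 16, then trapping of the alkenylalane with 2-isopropoxy-4,4,5,5-tetramethyl-1,3,2-dioxaborolane, should give 2-[(1E,6R)-9-(furan-3-yl)-2,6-dimethylnon-1-en-1-yl]-4,4,5,5-tetramethyl-1,3,2-dioxaborolane F2, which can be purified. Suzuki–Miyaura coupling of F2 with 15 (Pd(dppf)Cl2, Cs2CO3, THF/H2O, rt) returns to the route at 29.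

3. Step 10. The iodo-olefination may be incompletely E-selective, and the α-methyl aldehyde may epimerise or decompose on the Lewis-acidic chromium salts. The fallback builds the vinyl iodide from an alkyne. It sets out from 14: homologation with dimethyl (1-diazo-2-oxopropyl)phosphonate (K2CO3, MeOH, 0 °C) should give (5R)-4-methoxy-3-methyl-5-[(2R)-2-methylbut-3-yn-1-yl]furan-2(5H)-one F3. Hydrozirconation (Cp2Zr(H)Cl, THF, 0 °C) and iodinolysis (I2) should then give the E-iodide stereospecifically (syn addition, retention on iodination) and return to the route at 15.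

**Further compounds**

F1 | step 7 | (3R,5R)-5-methyl-2-oxotetrahydro-2H-pyran-3-yl 2-bromopropanoate | O=C1[C@H](OC(=O)C(C)Br)C[C@@H](C)CO1
F2 | step 16 | 2-[(1E,6R)-9-(furan-3-yl)-2,6-dimethylnon-1-en-1-yl]-4,4,5,5-tetramethyl-1,3,2-dioxaborolane | CC1(C)OB(/C=C(\C)CCC[C@@H](C)CCCc2ccoc2)OC1(C)C
F3 | step 10 | (5R)-4-methoxy-3-methyl-5-[(2R)-2-methylbut-3-yn-1-yl]furan-2(5H)-one | CC1=C(OC)[C@@H](C[C@@H](C)C#C)OC1=O
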